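**Strategy.** Lignan numbering is used: ring B is the tetrahydrofuran holding C7, C8, C8', C9' and its oxygen; ring A holds C7', C8', C8, C9. The route rests on the bond from C7 to its guaiacyl ring. The key step exploits the tertiary oxygen on ring-fusion carbon C8, vicinal and cis to that bond: its aryl(dimethyl)silyl ether delivers the aryl group through its ipso carbon to the ring B oxocarbenium ion formed from a mixture of C7 acetate epimers. One operation forms the C7–aryl bond, sets C7 stereoconvergently, fixes attachment para to the phenol oxygen and releases the C8 hydroxyl. The precursor is a silylated bicyclic lactol acetate.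

Key step: step 8

Remark: the absolute configuration is taken as drawn, (1R,2S,5S,6R) in 3,7-dioxabicyclo[3.3.0]octane numbering (C1 = C8, C2 = C7, C5 = C8', C6 = C7'); the ligand enantiomer in step 3 is chosen to match it.

**Step 1**
Reactants: 1 1-(benzyloxy)-4-bromo-2-methoxybenzene
Product: 3 [4-(benzyloxy)-3-methoxyphenyl]chlorodimethylsilane, via arylmagnesium bromide 2 (not isolated)
Conditions: Mg turnings, THF, 45 °C; then added to Me2SiCl2 (4 equiv), THF, 0 °C to rt; filtration under Ar, short-path distillation
Reagents that add atoms: dichlorodimethylsilane C[Si](C)(Cl)Cl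
Why: Grignard formation followed by substitution at silicon, with inverse addition to excess dichlorosilane, should stop at mono-arylation; no stereocentre is formed.

**Step 2**
Reactants: 4 α-methylene-γ-butyrolactone (3-methylenedihydrofuran-2(3H)-one)
Product: 6 3-(bromomethyl)furan-2(5H)-one, via dibromide 5 (not isolated)
Conditions: Br2 (1.0 equiv), CH2Cl2, 0 °C; then i-Pr2NEt (1.1 equiv), 0 °C to rt
Reagents that add atoms: bromine BrBr
Why: Bromination–dehydrobromination: anti addition of Br2 to the exocyclic alkene and E2 loss of HBr across C3–C4 with a hindered amine should give the conjugated endocyclic butenolide that keeps the primary allylic bromide; no stereocentre remains.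

**Step 3**
Reactants: 6 3-(bromomethyl)furan-2(5H)-one; 7 4-(benzyloxy)-3-methoxybenzaldehyde
Product: 9 (S)-4-{(R)-[4-(benzyloxy)-3-methoxyphenyl](hydroxy)methyl}-3-methylenedihydrofuran-2(3H)-one (anti adduct), via trimethylsilyl ether 8 (not isolated)
Conditions: CrCl2 (10 mol%), one enantiomer of 3,6-di-tert-butyl-1,8-bis(4-isopropyl-4,5-dihydrooxazol-2-yl)carbazole (12 mol%, chosen to give the (R)-carbinol), Mn powder (2 equiv), Me3SiCl (1.5 equiv), i-Pr2NEt (0.3 equiv), THF, rt; then 1 M HCl aq, THF, 0 °C
Reagents that add atoms: none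
Why: Catalytic asymmetric Nozaki–Hiyama–Kishi allylation: the allylchromium species (trivalent chromium, metal on the primary carbon) should add through C4 of the furanone in a chair transition state, the ring-fixed E-type geometry giving the anti adduct and the ligand choosing the aldehyde face, so that the (R)-carbinol C7' and the (S) ring carbon C8' are set together.

**Step 4**
Reactants: 9 anti homoallylic alcohol lactone
Product: 10 (3R,4S)-4-{(R)-[4-(benzyloxy)-3-methoxyphenyl](hydroxy)methyl}-3-hydroxy-3-(hydroxymethyl)dihydrofuran-2(3H)-one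
Conditions: K2OsO2(OH)4 (2 mol%), N-methylmorpholine N-oxide (1.5 equiv), citric acid (0.75 equiv), t-BuOH/H2O 1:1, rt
Reagents that add atoms: N-methylmorpholine N-oxide C[N+]1([O-])CCOCC1; water O
Why: Osmium-catalysed syn-dihydroxylation (citric-acid-accelerated for the electron-poor 1,1-disubstituted alkene) should occur on the face of the exocyclic alkene anti to the C4 side chain, placing the new tertiary hydroxyl (C8) trans and the hydroxymethyl group (C9) cis to that side chain.

**Step 5**
Reactants: 10 triol lactone
Product: 11 (1R,5S,6R)-6-[4-(benzyloxy)-3-methoxyphenyl]-1-hydroxy-3,7-dioxabicyclo[3.3.0]octan-2-one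
Conditions: camphorsulfonic acid (10 mol%), CH2Cl2, 4 Å MS, 0 °C to rt
Reagents that add atoms: none
Why: SN1 etherification: acid ionises the benzylic alcohol to a para-benzyloxy-stabilised cation that is captured by the cis-disposed primary C9 hydroxyl to close ring A, and the allylic-strain-minimised transition state (C8'–H eclipsing the aryl ring) together with reversibility should place the aryl group exo, i.e. (R) at C7'.

**Step 6**
Reactants: 11 bicyclic hydroxy lactone; 3 [4-(benzyloxy)-3-methoxyphenyl]chlorodimethylsilane
Product: 12 (1R,5S,6R)-6-[4-(benzyloxy)-3-methoxyphenyl]-1-{[4-(benzyloxy)-3-methoxyphenyl]dimethylsilyloxy}-3,7-dioxabicyclo[3.3.0]octan-2-one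
Conditions: imidazole (3 equiv), DMAP (0.2 equiv), DMF, rt to 40 °C
Reagents that add atoms: none
Why: Imidazole/DMAP-promoted O-silylation of the only free hydroxyl with the small aryldimethylsilyl chloride should install the tether on the tertiary C8 oxygen without touching a stereocentre.

**Step 7**
Reactants: 12 silyl ether lactone
Product: 14 (1R,5S,6R)-6-[4-(benzyloxy)-3-methoxyphenyl]-1-{[4-(benzyloxy)-3-methoxyphenyl]dimethylsilyloxy}-3,7-dioxabicyclo[3.3.0]oct-2-yl acetate (C2 epimer mixture), via aluminium hemiacetal 13 (not isolated)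
Conditions: i-Bu2AlH (1.2 equiv), CH2Cl2, −78 °C; then pyridine, DMAP, Ac2O, −78 to −20 °C
Reagents that add atoms: acetic anhydride CC(=O)OC(C)=O
Why: Reductive acetylation of a lactone: the aluminium hemiacetal formed at −78 °C should be trapped in situ by Ac2O/DMAP, which avoids the free lactol and any silyl migration; the new acetal centre C7 is formed as an epimer mixture that the next step makes irrelevant.

**Step 8**
Reactants: 14 silylated lactol acetate (C7 epimer mixture)
Product: 16 (1R,2S,5S,6R)-2,6-bis[4-(benzyloxy)-3-methoxyphenyl]-3,7-dioxabicyclo[3.3.0]octan-1-ol, via acetoxysilyl ether 15 (not isolated)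
Conditions: Me3SiOTf (0.2 equiv), 2,6-di-tert-butyl-4-methylpyridine (0.3 equiv), CH2Cl2, −78 to −40 °C; then 0.5 M HCl aq, THF, 0 °C
Reagents that add atoms: none
Why: Me3SiOTf ionises the anomeric acetate of either C7 epimer to one ring B oxocarbenium ion (C7=O+), which is attacked by the ipso carbon of the silicon-bound aryl group held on the adjacent C8 oxygen; loss of silicon from the resulting spiro cyclohexadienyl (β-silyl) cation rearomatises the ring and leaves the silyl group on O8 as acetoxysilyl ether 15, from which the acid work-up frees the tertiary alcohol. The closest known reaction type is the silicon-tethered intramolecular aryl delivery from 2-O-arylsilyl glycosyl donors that gives 1,2-cis C-aryl glycosides. The only ring closed is transient, a five-membered oxasilolane formed by 5-exo-trig spirocyclisation of the arene onto the oxocarbenium carbon, and it is opened again in the same step by ipso-desilylation. The new stereocentre C7 is controlled by the tether: the aryl group can only arrive on the face of ring B that carries the C8–O bond, which is also the convex face of the cis-fused bicycle, so both acetate epimers converge on the (S) centre with the aryl group exo. The step needs site selectivity on the arene (secured by the C–Si bond para to the benzyloxy group, so that attachment para to the phenol oxygen is built in), chemoselectivity for the anomeric acetate over the benzylic ether of ring A (low temperature and a substoichiometric promoter) and suppression of protodesilylation (hindered pyridine base).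

**Step 9**
Reactants: 16 tertiary alcohol
Product: 17 (1R,2S,5S,6R)-2,6-bis[4-(benzyloxy)-3-methoxyphenyl]-3,7-dioxabicyclo[3.3.0]oct-1-yl acetate
Conditions: Ac2O (5 equiv), Et3N (6 equiv), DMAP (0.5 equiv), CH2Cl2, rt to 40 °C
Reagents that add atoms: acetic anhydride CC(=O)OC(C)=O
Why: DMAP-catalysed (Steglich-type) acylation should acetylate the hindered tertiary alcohol, the only free hydroxyl, with retention at C8.

**Step 10**
Reactants: 17 dibenzyl ether acetate
Product: 18 (1R,2S,5S,6R)-2,6-bis(4-hydroxy-3-methoxyphenyl)-3,7-dioxabicyclo[3.3.0]oct-1-yl acetate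
Conditions: H2 (1 atm), Pd/C (10 wt%), EtOAc, rt, stopped at full debenzylation
Reagents that add atoms: none
Why: Catalytic hydrogenolysis should cleave both aryl benzyl ethers faster than the benzylic ring ethers, leaving the tertiary acetate and all four stereocentres untouched.

**Compound list**
1 | 1-(benzyloxy)-4-bromo-2-methoxybenzene | COc1cc(Br)ccc1OCc1ccccc1 | starting material
2 | [4-(benzyloxy)-3-methoxyphenyl]magnesium bromide | COc1cc([Mg]Br)ccc1OCc1ccccc1 | intermediate
3 | [4-(benzyloxy)-3-methoxyphenyl]chlorodimethylsilane | COc1cc([Si](C)(C)Cl)ccc1OCc1ccccc1 | intermediate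
4 | α-methylene-γ-butyrolactone | C=C1CCOC1=O | starting material
5 | 3-bromo-3-(bromomethyl)dihydrofuran-2(3H)-one (racemic) | BrCC1(Br)CCOC1=O | intermediate
6 | 3-(bromomethyl)furan-2(5H)-one | BrCC1=CCOC1=O | intermediate
7 | 4-(benzyloxy)-3-methoxybenzaldehyde | COc1cc(C=O)ccc1OCc1ccccc1 | starting material
8 | trimethylsilyl ether of 9 | COc1cc([C@H](O[Si](C)(C)C)[C@@H]2COC(=O)C2=C)ccc1OCc1ccccc1 | intermediate
9 | (S)-4-{(R)-[4-(benzyloxy)-3-methoxyphenyl](hydroxy)methyl}-3-methylenedihydrofuran-2(3H)-one | COc1cc([C@H](O)[C@@H]2COC(=O)C2=C)ccc1OCc1ccccc1 | intermediate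
10 | (3R,4S)-4-{(R)-[4-(benzyloxy)-3-methoxyphenyl](hydroxy)methyl}-3-hydroxy-3-(hydroxymethyl)dihydrofuran-2(3H)-one | COc1cc([C@H](O)[C@@H]2COC(=O)[C@]2(O)CO)ccc1OCc1ccccc1 | intermediate
11 | (1R,5S,6R)-6-[4-(benzyloxy)-3-methoxyphenyl]-1-hydroxy-3,7-dioxabicyclo[3.3.0]octan-2-one | COc1cc([C@@H]2OC[C@@]3(O)C(=O)OC[C@@H]23)ccc1OCc1ccccc1 | intermediate
12 | O1-[aryl(dimethyl)silyl] ether of 11 | COc1cc([C@@H]2OC[C@@]3(O[Si](C)(C)c4ccc(OCc5ccccc5)c(OC)c4)C(=O)OC[C@@H]23)ccc1OCc1ccccc1 | intermediate
13 | diisobutylaluminium hemiacetal of 12 (C2 epimer mixture) | COc1cc([C@@H]2OC[C@@]3(O[Si](C)(C)c4ccc(OCc5ccccc5)c(OC)c4)C(O[Al](CC(C)C)CC(C)C)OC[C@@H]23)ccc1OCc1ccccc1 | intermediate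
14 | silylated lactol acetate (C2 epimer mixture) | COc1cc([C@@H]2OC[C@@]3(O[Si](C)(C)c4ccc(OCc5ccccc5)c(OC)c4)C(OC(C)=O)OC[C@@H]23)ccc1OCc1ccccc1 | intermediate
15 | O1-[acetoxy(dimethyl)silyl] ether of 16 | COc1cc([C@@H]2OC[C@@]3(O[Si](C)(C)OC(C)=O)[C@H](c4ccc(OCc5ccccc5)c(OC)c4)OC[C@@H]23)ccc1OCc1ccccc1 | intermediate
16 | (1R,2S,5S,6R)-2,6-bis[4-(benzyloxy)-3-methoxyphenyl]-3,7-dioxabicyclo[3.3.0]octan-1-ol | COc1cc([C@@H]2OC[C@@]3(O)[C@H](c4ccc(OCc5ccccc5)c(OC)c4)OC[C@@H]23)ccc1OCc1ccccc1 | intermediate
17 | (1R,2S,5S,6R)-2,6-bis[4-(benzyloxy)-3-methoxyphenyl]-3,7-dioxabicyclo[3.3.0]oct-1-yl acetate | COc1cc([C@@H]2OC[C@@]3(OC(C)=O)[C@H](c4ccc(OCc5ccccc5)c(OC)c4)OC[C@@H]23)ccc1OCc1ccccc1 | intermediate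
18 | (1R,2S,5S,6R)-2,6-bis(4-hydroxy-3-methoxyphenyl)-3,7-dioxabicyclo[3.3.0]oct-1-yl acetate | COc1cc([C@@H]2OC[C@@]3(OC(C)=O)[C@H](c4ccc(O)c(OC)c4)OC[C@@H]23)ccc1O | target

**Step count and risks**

Total step count: 10. Longest linear sequence: 9 steps (steps 2 to 10, from 4).

Most likely to fail, in this order:

Step 8. The oxocarbenium ion may be attacked by the ortho carbon of the silyl arene (para to its methoxy group) instead of the ipso carbon, the aryl–silicon bond may be lost by protodesilylation before ionisation, or the ring A benzylic ether may ionise and scramble C7'. The fallback makes the same bond by carbonyl addition and sets out from 11. i-Bu2AlH (3 equiv, CH2Cl2, −78 °C) should give (1R,5S,6R)-6-[4-(benzyloxy)-3-methoxyphenyl]-3,7-dioxabicyclo[3.3.0]octane-1,2-diol F1. Excess Grignard reagent 2 (THF, 0 °C to rt) should add to its open hydroxy-aldehyde form to give the ring-B-opened benzylic triol F2 as C7 epimers. Camphorsulfonic acid (cat., CH2Cl2, 0 °C) should then close ring B by SN1 capture of the C7 benzylic cation by the C9' hydroxyl, with the aryl group exo, and the route is rejoined at 16.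

Step 3. Face selection at the aldehyde or anti selectivity may be insufficient with this electron-poor cyclic allyl bromide, and reductive dimerisation of 6 may outrun catalytic turnover. The fallback replaces chromium catalysis by asymmetric allylboration and sets out from 6. Miyaura-type borylation (B2pin2, Pd2(dba)3 cat., KOAc, toluene, 50 °C) should give 3-[(4,4,5,5-tetramethyl-1,3,2-dioxaborolan-2-yl)methyl]furan-2(5H)-one F3. Addition of F3 to 7 under catalysis by a chiral 3,3'-bis(2,4,6-triisopropylphenyl)-BINOL hydrogen phosphate (toluene, −30 °C; aqueous work-up) should proceed through the same closed chair transition state and return to 9.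

Step 5. Capture of the planar benzylic cation may show poor facial selectivity at C7', the cation may lose a proton to a styrene, or acid may induce translactonisation onto the benzylic oxygen. The fallback closes ring A at C9 instead of C7' and sets out from 10. TsCl (1.05 equiv, pyridine, 0 °C to 40 °C) should sulfonylate only the primary hydroxyl to give the C9 p-toluenesulfonate of 10 F4, which the neutral C7' hydroxyl should displace in situ (5-exo-tet SN2 at C9, configuration at C7' retained from step 3), returning to 11.

**Further compounds**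
F1 | step 8 | (1R,5S,6R)-6-[4-(benzyloxy)-3-methoxyphenyl]-3,7-dioxabicyclo[3.3.0]octane-1,2-diol (C2 epimer mixture) | COc1cc([C@@H]2OC[C@@]3(O)C(O)OC[C@@H]23)ccc1OCc1ccccc1
F2 | step 8 | (2R,3S,4R)-2-[4-(benzyloxy)-3-methoxyphenyl]-4-{[4-(benzyloxy)-3-methoxyphenyl](hydroxy)methyl}-3-(hydroxymethyl)tetrahydrofuran-4-ol (carbinol epimer mixture) | COc1cc([C@@H]2OC[C@@](O)(C(O)c3ccc(OCc4ccccc4)c(OC)c3)[C@H]2CO)ccc1OCc1ccccc1
F3 | step 3 | 3-[(4,4,5,5-tetramethyl-1,3,2-dioxaborolan-2-yl)methyl]furan-2(5H)-one | CC1(C)OB(CC2=CCOC2=O)OC1(C)C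
F4 | step 5 | C9 p-toluenesulfonate of 10 | COc1cc([C@H](O)[C@@H]2COC(=O)[C@]2(O)COS(=O)(=O)c3ccc(C)cc3)ccc1OCc1ccccc1
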